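**Retrosynthetic overview**

1. Target 11 ⇐ acid cleavage of the 7-O-methoxymethyl ether of 10 ⇐ C6–C1'' (sp2–sp3) Stille disconnection into aryl iodide 4 and (E)-geranyltributylstannane 9.
2. 4 ⇐ (2S)-hesperetin 1 by 7-O-MOM protection, Mitsunobu 3'-O-methylation and iodination at C6; 9 ⇐ tributyltin chloride 5 and geranyl chloride 6.
3. Structural feature used: rings A, B and C, the (S)-centre at C2 and the 4'-OMe are all present in 1. C6, flanked by O5 and O7, is the one ring A carbon ortho to the C5 hydroxyl that is hydrogen-bonded to the C4 carbonyl, so the iodine and then geranyl C1'' can be placed there.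
4. No ring is formed in the route and no stereocentre is made. No step uses carbonate, hydroxide or alkoxide base, because the C3 enolate would expel O1, open ring C and racemise C2; for that reason the 3'-O-methylation is a Mitsunobu reaction.

Key step: step 5

Remark on the chemistry: (2S)-hesperetin 1 is assumed to be used as enantiomerically pure material; the common racemic grade would have to be resolved first or replaced by aglycone released from (2S)-hesperidin.

**Route**

Step 1
Reactants: 1 (2S)-hesperetin
Product: 2 (S)-5-hydroxy-2-(3-hydroxy-4-methoxyphenyl)-7-(methoxymethoxy)chroman-4-one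
Conditions: MOMCl (1.05 equiv), i-Pr2NEt (1.2 equiv), CH2Cl2–THF, 0 °C
Reagents that add atoms: chloromethyl methyl ether, COCCl
Why: Williamson-type O-alkylation in which the 7-OH, para to the C4 carbonyl and by far the most acidic phenol, is the one ionised by the hindered amine at 0 °C, so one equivalent of MOMCl should cap O7 alone while the hydrogen-bonded 5-OH and the less acidic 3'-OH stay free, and a tertiary amine in CH2Cl2 is too weak to enolise C3 and open ring C.

Step 2
Reactants: 2 (S)-5-hydroxy-2-(3-hydroxy-4-methoxyphenyl)-7-(methoxymethoxy)chroman-4-one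
Product: 3 (S)-2-(3,4-dimethoxyphenyl)-5-hydroxy-7-(methoxymethoxy)chroman-4-one
Conditions: MeOH (3 equiv), PPh3 (1.3 equiv), DIAD (1.3 equiv), THF, 0 °C → rt
Reagents that add atoms: methanol, CO
Why: Mitsunobu etherification in which the unchelated 3'-phenol attacks the methoxyphosphonium ion without any carbonate or alkoxide base, so ring C cannot open through the C3 enolate and C2 should keep its configuration, while the chelated 5-OH reacts far more slowly and should stay free at this stoichiometry.

Step 3
Reactants: 3 (S)-2-(3,4-dimethoxyphenyl)-5-hydroxy-7-(methoxymethoxy)chroman-4-one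
Product: 4 (S)-2-(3,4-dimethoxyphenyl)-5-hydroxy-6-iodo-7-(methoxymethoxy)chroman-4-one
Conditions: BnMe3N[ICl2] (1.05 equiv), CaCO3, CH2Cl2–MeOH (5:2), rt, dark
Reagents that add atoms: benzyltrimethylammonium dichloroiodate, C[N+](C)(C)Cc1ccccc1.Cl[I-]Cl
Why: Electrophilic aromatic iodination in which ring A, with three oxygen donors, is far more nucleophilic than the veratrole ring B, and in 5-hydroxy-7-alkoxyflavonoids the free chelated 5-OH steers the reagent to its ortho carbon C6 and not to C8, while CaCO3 takes up the HCl so that the MOM acetal survives.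

Step 4
Reactants: 5 tributyltin chloride; 6 geranyl chloride
Product: 9 (E)-geranyltributylstannane, via hexabutylditin 7 (not isolated), via tributylstannyllithium 8 (not isolated)
Conditions: 5, Li (wire, excess), THF, 0 °C → rt; then 6, THF, −78 °C → rt
Reagents that add atoms: none
Why: Lithium reduces the tin chloride through the distannane to the stannyl anion, which displaces the primary allylic chloride by direct SN2 attack at C1 at low temperature and so leaves the (E)-trisubstituted alkene untouched; the chloride is chosen over the bromide because it is less prone to halogen–metal exchange and Wurtz coupling.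

Step 5
Reactants: 4 (S)-2-(3,4-dimethoxyphenyl)-5-hydroxy-6-iodo-7-(methoxymethoxy)chroman-4-one; 9 (E)-geranyltributylstannane
Product: 10 (S)-2-(3,4-dimethoxyphenyl)-6-[(E)-3,7-dimethylocta-2,6-dienyl]-5-hydroxy-7-(methoxymethoxy)chroman-4-one
Conditions: Pd(PPh3)4 (10 mol %), 9 (1.5 equiv), degassed amine-free DMF, 90 °C, Ar, no base
Reagents that add atoms: none
Why: Zerovalent palladium inserts into the C6–I bond of 4, the allylstannane transfers its geranyl group to palladium (SE2' transfer, then σ–π equilibration) to give an aryl(η3-geranyl)palladium species, and reductive elimination forms C6–C1''. The closest known reaction type is the Migita–Kosugi–Stille coupling of aryl iodides with prenyl- and geranylstannanes, which is known on 6-iodo-5-hydroxyflavonoids. No ring is closed and no stereocentre is created; C2 is a spectator, and because the medium holds no base the retro-oxa-Michael opening of ring C that would racemise it should not occur. The step needs attachment through the primary allyl terminus with the (E) alkene kept: the aryl group should go to the unsubstituted CH2 end because the other terminus is fully substituted, and E/Z exchange would need a σ-allyl bound to palladium through that tertiary carbon, which is disfavoured. Only one C–I bond is present, the 5-OH is tied up in its hydrogen bond to the C4 carbonyl and the 7-OH is masked, so the competitor to watch is hydrodeiodination at the hindered C6.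

Step 6
Reactants: 10 (S)-2-(3,4-dimethoxyphenyl)-6-[(E)-3,7-dimethylocta-2,6-dienyl]-5-hydroxy-7-(methoxymethoxy)chroman-4-one
Product: 11 (S)-2-(3,4-dimethoxyphenyl)-6-[(E)-3,7-dimethylocta-2,6-dienyl]-5,7-dihydroxychroman-4-one (target)
Conditions: 3 M aq. HCl–MeOH (1:4), 40 °C
Reagents that add atoms: none
Why: Acid-catalysed solvolysis of the aryl methoxymethyl acetal through the methoxymethyl oxocarbenium ion, which methanol traps; dilute acid at moderate temperature should leave the trisubstituted alkenes unprotonated, and the flavanone C2 centre is configurationally stable to acid.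

**Compound list**

1 | (2S)-hesperetin, (S)-5,7-dihydroxy-2-(3-hydroxy-4-methoxyphenyl)chroman-4-one | COc1ccc([C@@H]2CC(=O)c3c(O)cc(O)cc3O2)cc1O | starting material
2 | (S)-5-hydroxy-2-(3-hydroxy-4-methoxyphenyl)-7-(methoxymethoxy)chroman-4-one | COc1ccc([C@@H]2CC(=O)c3c(O)cc(OCOC)cc3O2)cc1O | intermediate
3 | (S)-2-(3,4-dimethoxyphenyl)-5-hydroxy-7-(methoxymethoxy)chroman-4-one | COc1ccc([C@@H]2CC(=O)c3c(O)cc(OCOC)cc3O2)cc1OC | intermediate
4 | (S)-2-(3,4-dimethoxyphenyl)-5-hydroxy-6-iodo-7-(methoxymethoxy)chroman-4-one | COc1ccc([C@@H]2CC(=O)c3c(cc(OCOC)c(I)c3O)O2)cc1OC | intermediate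
5 | tributyltin chloride | CCCC[Sn](Cl)(CCCC)CCCC | starting material
6 | geranyl chloride, (E)-1-chloro-3,7-dimethylocta-2,6-diene | CC(C)=CCC/C(C)=C/CCl | starting material
7 | hexabutylditin (not isolated) | CCCC[Sn](CCCC)(CCCC)[Sn](CCCC)(CCCC)CCCC | intermediate
8 | tributylstannyllithium (not isolated) | [Li][Sn](CCCC)(CCCC)CCCC | intermediate
9 | (E)-geranyltributylstannane, tributyl[(E)-3,7-dimethylocta-2,6-dienyl]stannane | CC(C)=CCC/C(C)=C/C[Sn](CCCC)(CCCC)CCCC | intermediate
10 | (S)-2-(3,4-dimethoxyphenyl)-6-[(E)-3,7-dimethylocta-2,6-dienyl]-5-hydroxy-7-(methoxymethoxy)chroman-4-one | COc1ccc([C@@H]2CC(=O)c3c(cc(OCOC)c(C/C=C(\C)CCC=C(C)C)c3O)O2)cc1OC | intermediate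
11 | (S)-2-(3,4-dimethoxyphenyl)-6-[(E)-3,7-dimethylocta-2,6-dienyl]-5,7-dihydroxychroman-4-one | COc1ccc([C@@H]2CC(=O)c3c(cc(O)c(C/C=C(\C)CCC=C(C)C)c3O)O2)cc1OC | target

**Step count**

Total: 6 steps. Longest linear sequence: 5 steps (steps 1, 2, 3, 5, 6 from hesperetin); step 4 is a one-step branch that joins at step 5.

**Steps most likely to fail**

Step 5. Oxidative addition at the doubly ortho-substituted, electron-rich C6–I bond may be slow, so that hydrodeiodination overtakes allyl transfer; some coupling through the tertiary allyl terminus is also possible. The fallback reverses the roles of the partners, sets out from 4 and comes back at 10. Iodide 4 would be stannylated with hexabutylditin (the compound numbered 7, here as a purchased reagent) and Pd(PPh3)4 in toluene at 100 °C to give the arylstannane (S)-2-(3,4-dimethoxyphenyl)-5-hydroxy-7-(methoxymethoxy)-6-(tributylstannyl)chroman-4-one F1. F1 would then be coupled with geranyl chloride 6 (Pd2(dba)3, tri(2-furyl)phosphine, THF, 50 °C). Oxidative addition then takes place at the reactive allylic chloride and the arene enters by transmetalation, which removes the slow insertion and the aryl–palladium iodide that is reduced. If branched coupling were the fault, the halide-free route given under step 3 would serve instead.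

Step 6. The acid needed for acetal cleavage may protonate the geranyl alkenes, leading to cyclisation onto the flanking 5- or 7-hydroxyl (chroman formation) or to addition of methanol. The fallback removes the acetal before the side chain is present and carries a fluoride-labile group through the coupling; it sets out from 4 and comes back at 11. Treatment of 4 with 3 M aq. HCl–MeOH at 40 °C should give (S)-2-(3,4-dimethoxyphenyl)-5,7-dihydroxy-6-iodochroman-4-one F2. Silylation of the unchelated 7-OH (TBSCl, imidazole, CH2Cl2, 0 °C) should give (S)-7-(tert-butyldimethylsilyloxy)-2-(3,4-dimethoxyphenyl)-5-hydroxy-6-iodochroman-4-one F3. Stille coupling with 9 under the conditions of step 5 should give (S)-7-(tert-butyldimethylsilyloxy)-2-(3,4-dimethoxyphenyl)-6-[(E)-3,7-dimethylocta-2,6-dienyl]-5-hydroxychroman-4-one F4. Desilylation with Et3N·3HF in THF at rt, neither strongly acidic nor basic, should then release 11.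

Step 3. The iodinating agent may attack C8 or ring B, or iodinate twice. The fallback gives up electrophilic halogenation and delivers the side chain from O5, which can reach only C6 as its ortho carbon; it sets out from 3 and comes back at 10. Mitsunobu etherification of the chelated 5-OH of 3 with geraniol (PPh3, DIAD, THF, rt) should give (S)-2-(3,4-dimethoxyphenyl)-5-[(E)-3,7-dimethylocta-2,6-dienyloxy]-7-(methoxymethoxy)chroman-4-one F5. Heating F5 with Florisil (activated magnesium silicate, MgSiO3) in toluene at 90 °C should bring about the known [1,3] O-to-C shift of aryl allyl ethers to the ortho carbon with the (E) alkene kept, giving 10. The 8-geranyl isomer from a [1,5] shift would be the by-product to separate.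

**Further compounds**

F1 | step 5 | (S)-2-(3,4-dimethoxyphenyl)-5-hydroxy-7-(methoxymethoxy)-6-(tributylstannyl)chroman-4-one | COc1ccc([C@@H]2CC(=O)c3c(cc(OCOC)c([Sn](CCCC)(CCCC)CCCC)c3O)O2)cc1OC
F2 | step 6 | (S)-2-(3,4-dimethoxyphenyl)-5,7-dihydroxy-6-iodochroman-4-one | COc1ccc([C@@H]2CC(=O)c3c(cc(O)c(I)c3O)O2)cc1OC
F3 | step 6 | (S)-7-(tert-butyldimethylsilyloxy)-2-(3,4-dimethoxyphenyl)-5-hydroxy-6-iodochroman-4-one | COc1ccc([C@@H]2CC(=O)c3c(cc(O[Si](C)(C)C(C)(C)C)c(I)c3O)O2)cc1OC
F4 | step 6 | (S)-7-(tert-butyldimethylsilyloxy)-2-(3,4-dimethoxyphenyl)-6-[(E)-3,7-dimethylocta-2,6-dienyl]-5-hydroxychroman-4-one | COc1ccc([C@@H]2CC(=O)c3c(cc(O[Si](C)(C)C(C)(C)C)c(C/C=C(\C)CCC=C(C)C)c3O)O2)cc1OC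
F5 | step 3 | (S)-2-(3,4-dimethoxyphenyl)-5-[(E)-3,7-dimethylocta-2,6-dienyloxy]-7-(methoxymethoxy)chroman-4-one | COc1ccc([C@@H]2CC(=O)c3c(cc(OCOC)cc3OC/C=C(\C)CCC=C(C)C)O2)cc1OC
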